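**Remark:** the target is epigallocatechin-(4β→8)-catechin (upper unit 2R,3R,4R; lower unit 2R,3S). (−)-Epigallocatechin, 3,5-bis(benzyloxy)phenol and 3,4-bis(benzyloxy)benzoic acid are treated as purchasable.

## Retrosynthetic overview

1. Last disconnections: nine benzyl ethers and one acetate; then the interflavan C4(upper)–C8(lower) bond, made by Lewis-acid coupling of a C4-activated penta-O-benzyl-epigallocatechin 3-acetate (from natural (−)-epigallocatechin) with tetra-O-benzyl-(+)-catechin, attack anti to the 3-acetoxy group giving 4β.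
2. The lower catechin unit is built de novo: its C3–OH and C2–H come from a reagent-controlled syn hydroboration–oxidation of a tetra-O-benzyl flav-2-ene (2,3-trans, 2R,3S).
3. Ring C of that flav-2-ene is closed by forming C2–C3 as a double bond: titanium-alkylidene carbonyl–olefin metathesis of 2-allyl-3,5-bis(benzyloxy)phenyl 3,4-bis(benzyloxy)benzoate.
4. Feature used: in the lower unit C2 carries the ring oxygen O1 and the ring B aryl, so at the acyl level it is the carbonyl carbon of an aryl benzoate on O1. C3–C4 is an allyl group on the neighbouring ring A carbon C4a, delivered there from O1 by a Claisen rearrangement.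
5. Ring order: rings A and B of the lower unit are bought; ring C of the lower unit forms in step 4; the three rings of the upper unit come intact from epigallocatechin; the units are joined in step 9.

Key step: step 4

## Route

Step 1
Reactants: 1 3,5-bis(benzyloxy)phenol
Product: 2 1-(allyloxy)-3,5-bis(benzyloxy)benzene
Conditions: allyl bromide, K2CO3, acetone, reflux
Reagents that add atoms: allyl bromide, C=CCBr
Why: Williamson O-allylation of the single free phenol should be clean and installs the three carbons that become C4, C3 and the methylene later lost as propene.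

Step 2
Reactants: 2 1-(allyloxy)-3,5-bis(benzyloxy)benzene
Product: 3 2-allyl-3,5-bis(benzyloxy)phenol
Conditions: PhNEt2, 190 °C
Reagents that add atoms: none
Why: The aromatic Claisen rearrangement ([3,3] shift, then tautomerisation) should move the allyl group to an ortho carbon, the two ortho positions being equivalent by symmetry, which bonds C4 to C4a and frees the oxygen that becomes O1.

Step 3
Reactants: 3 2-allyl-3,5-bis(benzyloxy)phenol; 4 3,4-bis(benzyloxy)benzoic acid
Product: 5 2-allyl-3,5-bis(benzyloxy)phenyl 3,4-bis(benzyloxy)benzoate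
Conditions: DCC, DMAP (cat.), CH2Cl2, rt
Reagents that add atoms: none
Why: Steglich esterification should acylate the phenol with the ring B acid, placing the future C2 on O1 at the carboxyl oxidation level.

Step 4
Reactants: 5 2-allyl-3,5-bis(benzyloxy)phenyl 3,4-bis(benzyloxy)benzoate
Product: 7 5,7-bis(benzyloxy)-2-[3,4-bis(benzyloxy)phenyl]-4H-chromene (tetra-O-benzyl flav-2-ene), via titanium alkylidene 6 (not isolated)
Conditions: TiCl4, TMEDA, Zn, PbCl2 (cat.), CH3CHBr2, THF/CH2Cl2, 0 °C to 65 °C
Reagents that add atoms: none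
Why: The reduced titanium ethylidene made from TiCl4, Zn, PbCl2 and CH3CHBr2 should first exchange with the only terminal olefin (loss of propene) to place a titanium alkylidene on the future C3 (6); this adds across the benzoate C=O and, by cycloreversion of the oxatitanacyclobutane, expels titanium oxide and leaves the C2=C3 double bond. The closest known reaction type is the Takai–Utimoto ester alkylidenation run as an olefinic-ester cyclisation (carbonyl–olefin metathesis), the titanium counterpart of enol ether ring-closing metathesis. Ring C of the lower unit (O1–C2–C3–C4–C4a–C8a) is the only ring closed, by intramolecular carbonyl olefination with the new C2=C3 bond endocyclic in a six-membered ring whose other atoms are held 1,2 on ring A, so the two ends are pre-organised. No stereocentre is formed here; C2 and C3 leave the step as a polarised aryl enol ether whose faces are differentiated in step 5. The step needs olefin exchange to precede direct ethylidenation of the ester and needs the four benzyl ethers to be inert: the ethylidene reagent is slow towards the conjugated aryl ester but fast towards the monosubstituted allyl terminus, and the substrate has no other carbonyl or olefin. Regiochemistry is not in question because the double bond can only form between the alkylidene carbon and the acyl carbon.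

Step 5
Reactants: 7 5,7-bis(benzyloxy)-2-[3,4-bis(benzyloxy)phenyl]-4H-chromene
Product: 9 (2R,3S)-5,7-bis(benzyloxy)-2-[3,4-bis(benzyloxy)phenyl]chroman-3-ol (tetra-O-benzyl-(+)-catechin), via isopinocampheyl(flavan-3-yl)borane 8 (not isolated)
Conditions: IpcBH2 (from (+)-α-pinene), THF, −25 °C to 0 °C; then NaOH, H2O2, 0 °C to rt
Reagents that add atoms: hydrogen peroxide, OO
Why: In this asymmetric hydroboration–oxidation boron should add to C3 (β to O1, the less substituted end of the aryl enol ether) and hydrogen to C2 from the same face, the face being chosen by the isopinocampheyl group in the sense established for 1-arylcycloalkenes (S carbinol), and oxidation with retention should give the 2,3-trans (2R,3S) alcohol, whose optical purity can be raised by recrystallisation.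

Step 6
Reactants: 10 (−)-epigallocatechin
Product: 11 (2R,3R)-5,7-bis(benzyloxy)-2-[3,4,5-tris(benzyloxy)phenyl]chroman-3-ol (penta-O-benzyl-epigallocatechin)
Conditions: BnBr, K2CO3, DMF, 0 °C to rt, N2
Reagents that add atoms: benzyl bromide, BrCc1ccccc1
Why: Williamson benzylation under carbonate base should etherify the five phenols only, leaving the secondary 3-OH and the C2 and C3 stereocentres untouched.

Step 7
Reactants: 11 penta-O-benzyl-epigallocatechin
Product: 12 (2R,3R,4S)-5,7-bis(benzyloxy)-4-(2-ethoxyethoxy)-2-[3,4,5-tris(benzyloxy)phenyl]chroman-3-ol (4β-ether, 3,4-trans)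
Conditions: DDQ, 2-ethoxyethanol, CH2Cl2, rt
Reagents that add atoms: 2-ethoxyethanol, CCOCCO
Why: DDQ benzylic oxidation (hydride abstraction at C4, activated by the 5- and 7-alkoxy groups) with capture by the alcohol anti to the 3-hydroxyl should give the 3,4-trans ether; the C4 configuration is not critical because this centre is ionised again in step 9.

Step 8
Reactants: 12 4β-(2-ethoxyethoxy) ether
Product: 13 (2R,3R,4S)-5,7-bis(benzyloxy)-4-(2-ethoxyethoxy)-2-[3,4,5-tris(benzyloxy)phenyl]chroman-3-yl acetate
Conditions: Ac2O, pyridine, DMAP (cat.), rt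
Reagents that add atoms: acetic anhydride, CC(=O)OC(C)=O
Why: DMAP-catalysed acetylation of the secondary alcohol should be straightforward and installs a neighbouring group that blocks the α face of C4 in the coupling.

Step 9
Reactants: 13 4β-(2-ethoxyethoxy) 3-acetate; 9 tetra-O-benzyl-(+)-catechin (in excess)
Product: 14 3-O-acetyl-penta-O-benzyl-epigallocatechin-(4β→8)-tetra-O-benzyl-catechin (upper unit 2R,3R,4R; lower unit 2R,3S)
Conditions: TMSOTf (cat.), CH2Cl2, −78 °C to −20 °C
Reagents that add atoms: none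
Why: Lewis-acid ionisation of the C4 ether and Friedel–Crafts alkylation at C8 of 9 (the most nucleophilic and least hindered ring A position of a 5,7-di-O-benzylflavan) should occur anti to the axial 3-acetoxy group, helped by its participation, and so set the 3,4-trans 4β (4R) linkage.

Step 10
Reactants: 14 nona-O-benzyl dimer 3-acetate
Product: 15 penta-O-benzyl-epigallocatechin-(4β→8)-tetra-O-benzyl-catechin (both 3-OH free)
Conditions: NaOMe (cat.), MeOH/THF, rt
Reagents that add atoms: none
Why: Zemplén transesterification should remove the acetate while benzyl ethers, stereocentres and the interflavan bond are inert to methoxide.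

Step 11
Reactants: 15 nona-O-benzyl dimer
Product: 16 epigallocatechin-(4β→8)-catechin, (2R,3R,4R)-2-(3,4,5-trihydroxyphenyl)-4-[(2R,3S)-2-(3,4-dihydroxyphenyl)-3,5,7-trihydroxychroman-8-yl]chroman-3,5,7-triol
Conditions: H2 (1 atm), Pd(OH)2/C, THF/MeOH/H2O, rt
Reagents that add atoms: none
Why: Neutral hydrogenolysis of the nine benzyl ethers should free all phenols without cleaving the acid-labile interflavan bond or the benzylic C2–O1 bonds.

## Compound list

1 | 3,5-bis(benzyloxy)phenol | Oc1cc(OCc2ccccc2)cc(OCc2ccccc2)c1 | starting material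
2 | 1-(allyloxy)-3,5-bis(benzyloxy)benzene | C=CCOc1cc(OCc2ccccc2)cc(OCc2ccccc2)c1 | intermediate
3 | 2-allyl-3,5-bis(benzyloxy)phenol | C=CCc1c(O)cc(OCc2ccccc2)cc1OCc1ccccc1 | intermediate
4 | 3,4-bis(benzyloxy)benzoic acid | OC(=O)c1ccc(OCc2ccccc2)c(OCc2ccccc2)c1 | starting material
5 | 2-allyl-3,5-bis(benzyloxy)phenyl 3,4-bis(benzyloxy)benzoate | C=CCc1c(OC(=O)c2ccc(OCc3ccccc3)c(OCc3ccccc3)c2)cc(OCc2ccccc2)cc1OCc1ccccc1 | intermediate
6 | dichlorotitanium alkylidene at the former internal allyl carbon of 5 (TMEDA ligand omitted) | Cl[Ti](Cl)=CCc1c(OC(=O)c2ccc(OCc3ccccc3)c(OCc3ccccc3)c2)cc(OCc2ccccc2)cc1OCc1ccccc1 | intermediate (not isolated)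
7 | 5,7-bis(benzyloxy)-2-[3,4-bis(benzyloxy)phenyl]-4H-chromene | C1(c2ccc(OCc3ccccc3)c(OCc3ccccc3)c2)=CCc2c(OCc3ccccc3)cc(OCc3ccccc3)cc2O1 | intermediate
8 | isopinocampheyl(2,3-trans-flavan-3-yl)borane from 7 | C[C@H]1[C@H](B[C@H]2Cc3c(OCc4ccccc4)cc(OCc4ccccc4)cc3O[C@@H]2c2ccc(OCc3ccccc3)c(OCc3ccccc3)c2)C[C@@H]2C[C@H]1C2(C)C | intermediate (not isolated)
9 | (2R,3S)-5,7-bis(benzyloxy)-2-[3,4-bis(benzyloxy)phenyl]chroman-3-ol | O[C@H]1Cc2c(OCc3ccccc3)cc(OCc3ccccc3)cc2O[C@@H]1c1ccc(OCc2ccccc2)c(OCc2ccccc2)c1 | intermediate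
10 | (−)-epigallocatechin, (2R,3R)-2-(3,4,5-trihydroxyphenyl)chroman-3,5,7-triol | O[C@@H]1Cc2c(O)cc(O)cc2O[C@@H]1c1cc(O)c(O)c(O)c1 | starting material
11 | (2R,3R)-5,7-bis(benzyloxy)-2-[3,4,5-tris(benzyloxy)phenyl]chroman-3-ol | O[C@@H]1Cc2c(OCc3ccccc3)cc(OCc3ccccc3)cc2O[C@@H]1c1cc(OCc2ccccc2)c(OCc2ccccc2)c(OCc2ccccc2)c1 | intermediate
12 | (2R,3R,4S)-5,7-bis(benzyloxy)-4-(2-ethoxyethoxy)-2-[3,4,5-tris(benzyloxy)phenyl]chroman-3-ol | O[C@@H]1[C@@H](OCCOCC)c2c(OCc3ccccc3)cc(OCc3ccccc3)cc2O[C@@H]1c1cc(OCc2ccccc2)c(OCc2ccccc2)c(OCc2ccccc2)c1 | intermediate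
13 | (2R,3R,4S)-5,7-bis(benzyloxy)-4-(2-ethoxyethoxy)-2-[3,4,5-tris(benzyloxy)phenyl]chroman-3-yl acetate | CC(=O)O[C@@H]1[C@@H](OCCOCC)c2c(OCc3ccccc3)cc(OCc3ccccc3)cc2O[C@@H]1c1cc(OCc2ccccc2)c(OCc2ccccc2)c(OCc2ccccc2)c1 | intermediate
14 | 3-O-acetyl-penta-O-benzyl-epigallocatechin-(4β→8)-tetra-O-benzyl-catechin | CC(=O)O[C@@H]1[C@@H](c2c(OCc3ccccc3)cc(OCc3ccccc3)c3c2O[C@H](c2ccc(OCc4ccccc4)c(OCc4ccccc4)c2)[C@@H](O)C3)c2c(OCc3ccccc3)cc(OCc3ccccc3)cc2O[C@@H]1c1cc(OCc2ccccc2)c(OCc2ccccc2)c(OCc2ccccc2)c1 | intermediate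
15 | penta-O-benzyl-epigallocatechin-(4β→8)-tetra-O-benzyl-catechin | O[C@@H]1[C@@H](c2c(OCc3ccccc3)cc(OCc3ccccc3)c3c2O[C@H](c2ccc(OCc4ccccc4)c(OCc4ccccc4)c2)[C@@H](O)C3)c2c(OCc3ccccc3)cc(OCc3ccccc3)cc2O[C@@H]1c1cc(OCc2ccccc2)c(OCc2ccccc2)c(OCc2ccccc2)c1 | intermediate
16 | epigallocatechin-(4β→8)-catechin | Oc1cc(O)c2c(c1)O[C@H](c1cc(O)c(O)c(O)c1)[C@H](O)[C@H]2c1c(O)cc(O)c2c1O[C@H](c1ccc(O)c(O)c1)[C@@H](O)C2 | target

## Step count and risks

Total steps: 11. Longest linear sequence: 8 (steps 1–5, then 9–11).

Steps most likely to fail: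

**Step 4.** The risk is direct ethylidenation of the ester before olefin exchange, which would stall at an acyclic enol ether, or migration of the allyl double bond into conjugation. The fallback sets out from 5: Petasis methylenation with Cp2TiMe2 in toluene at 65 °C should give the isolable acyclic enol ether 2-allyl-3,5-bis(benzyloxy)phenyl 1-[3,4-bis(benzyloxy)phenyl]ethenyl ether F1. Ring-closing olefin metathesis of F1 with the second-generation Grubbs catalyst in toluene at 80 °C, with loss of ethylene, should then close C2=C3 and return to 7.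

**Step 5.** The risk is poor facial selectivity of the chiral borane on the oxygen-substituted olefin, or β-elimination of the β-aryloxy borane before oxidation. The fallback sets out from 7: BH3·SMe2 in THF at 0 °C followed by NaOH/H2O2 should give, through the racemic 2,3-trans flavan-3-ylborane F2, the racemic trans alcohol, that is 9 together with (2S,3R)-tetra-O-benzyl-ent-catechin F3. The racemate is used in excess in the coupling with enantiopure 13 under the step 9 conditions, and the diastereomeric dimer acetate F4 is removed by chromatography; the route is rejoined at 14.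

**Step 9.** The risk is self-condensation of the electrophile, competing attack at C6, or further alkylation of the product to oligomers. The fallback sets out from 13: exchange of the 4-alkoxy group with benzothiazole-2-thiol and BF3·OEt2 in CH2Cl2 at 0 °C should give the 4β-(benzothiazol-2-ylthio) acetate F5. Thiophilic activation of F5 with AgBF4 in THF at 0 °C in the presence of 9 should deliver the same 4β→8 product and return to 14.

## Further compounds

F1 | step 4 | 2-allyl-3,5-bis(benzyloxy)phenyl 1-[3,4-bis(benzyloxy)phenyl]ethenyl ether | C=CCc1c(OC(=C)c2ccc(OCc3ccccc3)c(OCc3ccccc3)c2)cc(OCc2ccccc2)cc1OCc1ccccc1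
F2 | step 5 | racemic 2,3-trans-{5,7-bis(benzyloxy)-2-[3,4-bis(benzyloxy)phenyl]chroman-3-yl}borane (enantiomer leading to 9 drawn) | B[C@H]1Cc2c(OCc3ccccc3)cc(OCc3ccccc3)cc2O[C@@H]1c1ccc(OCc2ccccc2)c(OCc2ccccc2)c1
F3 | step 5 | (2S,3R)-5,7-bis(benzyloxy)-2-[3,4-bis(benzyloxy)phenyl]chroman-3-ol (enantiomer of 9) | O[C@@H]1Cc2c(OCc3ccccc3)cc(OCc3ccccc3)cc2O[C@H]1c1ccc(OCc2ccccc2)c(OCc2ccccc2)c1
F4 | step 5 | diastereomer of 14 with a (2S,3R) lower unit | CC(=O)O[C@@H]1[C@@H](c2c(OCc3ccccc3)cc(OCc3ccccc3)c3c2O[C@@H](c2ccc(OCc4ccccc4)c(OCc4ccccc4)c2)[C@H](O)C3)c2c(OCc3ccccc3)cc(OCc3ccccc3)cc2O[C@@H]1c1cc(OCc2ccccc2)c(OCc2ccccc2)c(OCc2ccccc2)c1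
F5 | step 9 | 4β-(benzothiazol-2-ylthio)-5,7-bis(benzyloxy)-2-[3,4,5-tris(benzyloxy)phenyl]chroman-3-yl acetate (2,3-cis-3,4-trans) | CC(=O)O[C@@H]1[C@@H](Sc2nc3ccccc3s2)c2c(OCc3ccccc3)cc(OCc3ccccc3)cc2O[C@@H]1c1cc(OCc2ccccc2)c(OCc2ccccc2)c(OCc2ccccc2)c1
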